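**Retrosynthetic overview**

1. The lactol ring is closed last, by acid unmasking of a dioxane acetal onto the ring-fusion hydroxyl; the cyclohexane tertiary carbinol comes from equatorial MeLi addition to a ketone.
2. The halves are joined at the cyclohexane CH that carries the two-carbon tether: aldol condensation of aldehyde 26 with the regiodefined enolate of 34, then 1,4-reduction.
3. In the left half the tether is placed on the CH next to the C(CH3)2 group by a Johnson–Claisen rearrangement of a CBS-derived allylic alcohol; the same step puts the ring alkene in its final position.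
4. The seven-membered ring comes from a six-membered one. In the hydroazulene, the C(CH3)2 ring atom sits between the ring-fusion CH shared with the cyclopentane and the carbon that later bears the tether; it is therefore inserted next to the carbonyl of a cis-hydrindan-4-one by a silver-promoted semipinacol shift of a β-hydroxy selenide.
5. Ring order, left: cyclohexanone, then cyclopentene (metathesis), then cycloheptanone (ring expansion). Right: cyclohexenone, then after coupling the oxygen heterocycle.

Key step: step 8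

Remark on the chemistry: the lactol is assumed to equilibrate between its anomers; the target is the anomer with equatorial OH, taken as the form that predominates and is isolated. Compounds 27 and 33 (as a THF solution) are taken as commercial.

**Left half**

Step 1
Reactants: 1 9-methoxy-9-borabicyclo[3.3.1]nonane; 2 isopropenylmagnesium bromide
Product: 3 9-(prop-1-en-2-yl)-9-borabicyclo[3.3.1]nonane
Conditions: THF/pentane, −78 → 23 °C; filtration, distillation
Reagents that add atoms: none
Why: Transmetalation of the Grignard reagent onto boron gives a methoxyborate that should collapse with loss of Mg(OMe)Br, the standard preparation of B-organyl-9-BBN reagents.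

Step 2
Reactants: 4 cyclohex-2-en-1-one; 3 9-(prop-1-en-2-yl)-9-borabicyclo[3.3.1]nonane
Product: 7 (2R,3S)-2-allyl-3-(prop-1-en-2-yl)cyclohexan-1-one, via boron enolate 5 (not isolated), via lithium enolate 6 (not isolated)
Conditions: [Rh(OMe)(cod)]2 (1.5 mol %), (S)-BINAP (3.3 mol %), toluene, 80 °C; then n-BuLi, THF, −78 °C; allyl bromide, −78 → 0 °C
Reagents that add atoms: allyl bromide, C=CCBr
Why: Hayashi-type rhodium/BINAP-catalysed asymmetric 1,4-addition of a B-organyl-9-BBN should set the isopropenyl-bearing centre under catalyst control and leave a regiodefined boron enolate, which after conversion into the lithium enolate is allylated anti to the new substituent.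

Step 3
Reactants: 7 (2R,3S)-2-allyl-3-(prop-1-en-2-yl)cyclohexan-1-one
Product: 9 (3aS,7aS)-1-methyl-3,3a,5,6,7,7a-hexahydro-4H-inden-4-one, via trans-fused ketone 8 (not isolated)
Conditions: second-generation Grubbs catalyst (2 mol %), CH2Cl2, 40 °C; then DBU, 23 °C
Reagents that add atoms: none
Why: Ring-closing metathesis of the allyl and isopropenyl groups closes the cyclopentene, and the α-centre should then equilibrate through the enol to the less strained cis ring fusion.

Step 4
Reactants: 9 (3aS,7aS)-1-methyl-3,3a,5,6,7,7a-hexahydro-4H-inden-4-one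
Product: 10 (1S,3aS,7aS)-1-hydroxy-1-methyloctahydro-4H-inden-4-one
Conditions: Mn(dpm)3 (5 mol %), PhSiH3, O2 (1 atm), i-PrOH, 0 → 23 °C
Reagents that add atoms: dioxygen, O=O
Why: Mukaiyama hydration by hydrogen-atom transfer gives the tertiary radical (Markovnikov), which should be trapped by O2 on the convex face of the cis-hydrindane, placing OH syn to the ring-fusion hydrogens.

Step 5
Reactants: 10 (1S,3aS,7aS)-1-hydroxy-1-methyloctahydro-4H-inden-4-one
Product: 11 (1S,3aS,7aS)-1-methyl-1-[(triethylsilyl)oxy]octahydro-4H-inden-4-one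
Conditions: Et3SiOTf, 2,6-lutidine, CH2Cl2, −78 °C
Reagents that add atoms: triethylsilyl trifluoromethanesulfonate, CC[Si](CC)(CC)OS(=O)(=O)C(F)(F)F
Why: Silyl triflate silylation of a tertiary alcohol is fast at low temperature and should leave the ketone untouched.

Step 6
Reactants: 12 acetone; 13 benzeneselenol
Product: 14 2,2-bis(phenylselanyl)propane
Conditions: PhSeH (2 equiv in all), ZnCl2 (0.5 equiv), CH2Cl2, 23 °C
Reagents that add atoms: benzeneselenol, [SeH]c1ccccc1
Why: Lewis-acid selenoketalisation of a ketone is the standard entry to selenoketals and consumes two molecules of the selenol per carbonyl group with loss of water, so the second equivalent of 13 is entered on the line above.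

Step 7
Reactants: 11 (1S,3aS,7aS)-1-methyl-1-[(triethylsilyl)oxy]octahydro-4H-inden-4-one; 14 2,2-bis(phenylselanyl)propane
Product: 16 cis-fused 1-methyl-4-[2-(phenylselanyl)propan-2-yl]-1-[(triethylsilyl)oxy]octahydro-1H-inden-4-ol, via selenoalkyllithium 15 (not isolated)
Conditions: n-BuLi, THF, −78 °C; then 11, −78 °C; NH4Cl (aq)
Reagents that add atoms: none
Why: Selenium/lithium exchange gives a strongly nucleophilic, weakly basic α-selenoalkyllithium that should add to the enolisable ketone from its convex face (Krief reagent); the carbinol configuration is lost in step 8.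

Step 8
Reactants: 16 cis-fused 1-methyl-4-[2-(phenylselanyl)propan-2-yl]-1-[(triethylsilyl)oxy]octahydro-1H-inden-4-ol
Product: 17 cis-fused 1,4,4-trimethyl-1-[(triethylsilyl)oxy]octahydroazulen-5(1H)-one
Conditions: AgBF4 (1.5 equiv), basic Al2O3, CH2Cl2, 0 → 23 °C
Reagents that add atoms: none
Why: Ag+ binds the soft selenium and turns PhSe into a leaving group; ionisation at the tertiary exocyclic carbon is concerted with a 1,2-shift of a ring bond from the carbinol carbon, and loss of the hydroxyl proton gives the ring-enlarged ketone (semipinacol shift of Tiffeneau–Demjanov type). The closest known reaction is the Krief ring enlargement of β-hydroxyalkyl selenides, which turns cyclohexanones into 2,2-dimethylcycloheptanones. No ring is closed: the six-membered ring becomes seven-membered by a 1,2-alkyl shift that inserts the C(CH3)2 atom between the carbonyl carbon and the ring-fusion carbon. No new stereocentre is formed; the migrating ring-fusion carbon moves with retention, so the cis fusion of step 3 and the carbinol centre of step 4 are carried over. The step needs migration of the ring-fusion CH and not of the CH2 on the other side of the carbinol; the higher substitution of the methine, which better stabilises the electron-poor transition state, should secure this as in 2-alkylcyclohexanone cases. The non-basic silver conditions should disfavour oxirane formation.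

Step 9
Reactants: 17 cis-fused 1,4,4-trimethyl-1-[(triethylsilyl)oxy]octahydroazulen-5(1H)-one
Product: 18 cis-fused 1,4,4,6-tetramethyl-1-[(triethylsilyl)oxy]octahydroazulen-5(1H)-one (C-6 epimers)
Conditions: LiN(i-Pr)2, THF, −78 °C; MeI, −78 → 0 °C
Reagents that add atoms: iodomethane, CI
Why: The ketone can enolise only away from the quaternary carbon, so enolate methylation is regiospecific; the new centre becomes sp2 in step 10.

Step 10
Reactants: 18 cis-fused 1,4,4,6-tetramethyl-1-[(triethylsilyl)oxy]octahydroazulen-5(1H)-one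
Product: 20 cis-fused 1,4,4,6-tetramethyl-1-[(triethylsilyl)oxy]-2,3,3a,4,8,8a-hexahydroazulen-5(1H)-one, via silyl enol ether 19 (not isolated)
Conditions: LiN(i-Pr)2, Me3SiCl, THF, −78 °C; then Pd(OAc)2 (1.1 equiv), MeCN, 23 °C
Reagents that add atoms: none
Why: Saegusa–Ito oxidation of the only possible silyl enol ether should give the endocyclic 2-methyl enone.

Step 11
Reactants: 20 cis-fused 1,4,4,6-tetramethyl-1-[(triethylsilyl)oxy]-2,3,3a,4,8,8a-hexahydroazulen-5(1H)-one
Product: 21 cis-fused 1,4,4,6-tetramethyl-1-[(triethylsilyl)oxy]-1,2,3,3a,4,5,8,8a-octahydroazulen-5-ol (C-5 epimers)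
Conditions: i-Bu2AlH, CH2Cl2, −78 °C
Reagents that add atoms: none
Why: The small aluminium hydride should reduce the hindered enone in the 1,2-sense; the carbinol configuration is irrelevant for step 12.

Step 12
Reactants: 21 cis-fused 1,4,4,6-tetramethyl-1-[(triethylsilyl)oxy]-1,2,3,3a,4,5,8,8a-octahydroazulen-5-ol
Product: 22 cis-fused 1,4,4,6-tetramethyl-1-[(triethylsilyl)oxy]-1,2,3,3a,4,7,8,8a-octahydroazulen-7-ol (C-7 epimers)
Conditions: Ph3SiOReO3 (2 mol %), Et2O, 0 → 23 °C
Reagents that add atoms: none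
Why: Rhenium-oxo-catalysed 1,3-transposition of the allylic alcohol ([3,3] shift of the perrhenate ester) should move the hydroxyl from the neopentyl carbon next to C(CH3)2 to the unhindered end of the allyl system.

Step 13
Reactants: 22 cis-fused 1,4,4,6-tetramethyl-1-[(triethylsilyl)oxy]-1,2,3,3a,4,7,8,8a-octahydroazulen-7-ol
Product: 23 cis-fused 1,4,4,6-tetramethyl-1-[(triethylsilyl)oxy]-2,3,3a,4,8,8a-hexahydroazulen-7(1H)-one
Conditions: MnO2, CH2Cl2, 23 °C
Reagents that add atoms: none
Why: Allylic oxidation with MnO2 merges both carbinol epimers into the transposed enone; any unrearranged 21 returns to 20 and can be recycled.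

Step 14
Reactants: 23 cis-fused 1,4,4,6-tetramethyl-1-[(triethylsilyl)oxy]-2,3,3a,4,8,8a-hexahydroazulen-7(1H)-one
Product: 24 (7R)-1,4,4,6-tetramethyl-1-[(triethylsilyl)oxy]-1,2,3,3a,4,7,8,8a-octahydroazulen-7-ol
Conditions: (S)-1-methyl-3,3-diphenyltetrahydro-1H,3H-pyrrolo[1,2-c][1,3,2]oxazaborole (20 mol %), BH3·SMe2, THF, −40 °C
Reagents that add atoms: none
Why: Corey–Bakshi–Shibata reduction, with the α-methyl alkenyl carbon as the large group, should give the (R)-carbinol under reagent control, with OH on the face opposite to the ring-fusion hydrogens.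

Step 15
Reactants: 24 (7R)-1,4,4,6-tetramethyl-1-[(triethylsilyl)oxy]-1,2,3,3a,4,7,8,8a-octahydroazulen-7-ol
Product: 25 ethyl 2-{1,4,4,6-tetramethyl-1-[(triethylsilyl)oxy]-1,2,3,3a,4,5,8,8a-octahydroazulen-5-yl}acetate
Conditions: MeC(OEt)3, EtCO2H (cat.), xylene, 140 °C
Reagents that add atoms: triethyl orthoacetate, CC(OCC)(OCC)OCC
Why: Johnson–Claisen rearrangement forms the C–C bond at the neopentyl ring carbon intramolecularly and suprafacially, so the carbinol configuration is transferred to the new centre (chain anti to the ring-fusion hydrogens) and the alkene lands in its final position; the cyclohexenol analogue with the same methyl pattern is a known substrate type.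

Step 16
Reactants: 25 ethyl 2-{1,4,4,6-tetramethyl-1-[(triethylsilyl)oxy]-1,2,3,3a,4,5,8,8a-octahydroazulen-5-yl}acetate
Product: 26 2-{1,4,4,6-tetramethyl-1-[(triethylsilyl)oxy]-1,2,3,3a,4,5,8,8a-octahydroazulen-5-yl}acetaldehyde
Conditions: i-Bu2AlH, CH2Cl2, −78 °C
Reagents that add atoms: none
Why: Partial reduction of an ester to the aldehyde through the stable tetrahedral aluminium intermediate at low temperature.

**Right half**

Step 17
Reactants: 27 1,4-dioxaspiro[4.5]dec-6-en-8-one
Product: 28 7-iodo-1,4-dioxaspiro[4.5]dec-6-en-8-one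
Conditions: I2, pyridine, CH2Cl2, 0 → 23 °C
Reagents that add atoms: iodine, II
Why: α-Iodination of an enone by pyridine addition, iodination and elimination (Johnson procedure).

Step 18
Reactants: 28 7-iodo-1,4-dioxaspiro[4.5]dec-6-en-8-one
Product: 29 7-methyl-1,4-dioxaspiro[4.5]dec-6-en-8-one
Conditions: trimethylboroxine, Pd(PPh3)4 (5 mol %), K2CO3, dioxane, 90 °C
Reagents that add atoms: trimethylboroxine, CB1OB(C)OB(C)O1
Why: Suzuki–Miyaura methylation of an α-iodoenone.

Step 19
Reactants: 29 7-methyl-1,4-dioxaspiro[4.5]dec-6-en-8-one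
Product: 30 (8S)-7-methyl-1,4-dioxaspiro[4.5]dec-6-en-8-ol
Conditions: (R)-1-methyl-3,3-diphenyltetrahydro-1H,3H-pyrrolo[1,2-c][1,3,2]oxazaborole (10 mol %), BH3·SMe2, THF, −20 °C
Reagents that add atoms: none
Why: Corey–Bakshi–Shibata reduction of an α-substituted cyclic enone should set the carbinol centre (later the ring-fusion CH–O) under reagent control.

Step 20
Reactants: 30 (8S)-7-methyl-1,4-dioxaspiro[4.5]dec-6-en-8-ol
Product: 31 tert-butyl{[(8S)-7-methyl-1,4-dioxaspiro[4.5]dec-6-en-8-yl]oxy}dimethylsilane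
Conditions: t-BuMe2SiCl, imidazole, DMF, 23 °C
Reagents that add atoms: tert-butylchlorodimethylsilane, CC(C)(C)[Si](C)(C)Cl
Why: Standard silylation of a secondary alcohol.

Step 21
Reactants: 31 tert-butyl{[(8S)-7-methyl-1,4-dioxaspiro[4.5]dec-6-en-8-yl]oxy}dimethylsilane
Product: 32 (4S)-4-[(tert-butyldimethylsilyl)oxy]-3-methylcyclohex-2-en-1-one
Conditions: pyridinium p-toluenesulfonate, acetone/H2O, 50 °C
Reagents that add atoms: water, O
Why: Mild acid hydrolysis of the allylic ketal should unveil the enone without cleaving the silyl ether.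

Step 22
Reactants: 32 (4S)-4-[(tert-butyldimethylsilyl)oxy]-3-methylcyclohex-2-en-1-one; 33 [2-(1,3-dioxan-2-yl)ethyl]magnesium bromide
Product: 34 tert-butyl({(1S,2S)-2-[2-(1,3-dioxan-2-yl)ethyl]-2-methyl-4-[(trimethylsilyl)oxy]cyclohex-3-en-1-yl}oxy)dimethylsilane
Conditions: CuBr·SMe2 (10 mol %), Me3SiCl, HMPA, THF, −78 → −40 °C; Et3N
Reagents that add atoms: chlorotrimethylsilane, C[Si](C)(C)Cl
Why: Copper-catalysed, Me3SiCl-accelerated conjugate addition should form the quaternary carbon anti to the neighbouring silyloxy group (the trans rule for 4-substituted cyclohexenones) and trap the enolate regiospecifically.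

**Union and endgame**

Step 23
Reactants: 34 tert-butyl({(1S,2S)-2-[2-(1,3-dioxan-2-yl)ethyl]-2-methyl-4-[(trimethylsilyl)oxy]cyclohex-3-en-1-yl}oxy)dimethylsilane; 26 2-{1,4,4,6-tetramethyl-1-[(triethylsilyl)oxy]-1,2,3,3a,4,5,8,8a-octahydroazulen-5-yl}acetaldehyde
Product: 36 β-hydroxy ketone aldol adduct (diastereomer mixture), via lithium enolate 35 (not isolated)
Conditions: MeLi, THF, 0 °C; then 26, −78 °C; NH4Cl (aq)
Reagents that add atoms: none
Why: Cleavage of the silyl enol ether by MeLi gives the regiodefined lithium enolate, which should add to the aldehyde (aldol addition); both new centres are removed in steps 24 and 25.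

Step 24
Reactants: 36 β-hydroxy ketone aldol adduct
Product: 38 α-alkylidene ketone (E/Z mixture), via mesylate 37 (not isolated)
Conditions: MeSO2Cl, Et3N, CH2Cl2, 0 °C; then DBU, 23 °C
Reagents that add atoms: none
Why: Mesylation and E1cB elimination give the conjugated exocyclic enone; its geometry is irrelevant.

Step 25
Reactants: 38 α-alkylidene ketone
Product: 39 saturated ketone with the tether equatorial (cis to the angular methyl)
Conditions: [(Ph3P)CuH]6, wet toluene, 23 °C; then K2CO3, MeOH, 23 °C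
Reagents that add atoms: none
Why: Copper hydride 1,4-reduction is chemoselective for the enone over the trisubstituted ring alkene, and base equilibration of the α-centre should favour the equatorial tether.

Step 26
Reactants: 39 saturated ketone
Product: 40 tertiary alcohol (axial OH, equatorial CH3)
Conditions: MeLi, CeCl3, THF, −78 °C
Reagents that add atoms: methyllithium, [Li]C
Why: The organocerium reagent should add from the equatorial side because the axial face is blocked 1,3-diaxially by the angular methyl group, and cerium suppresses enolisation.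

Step 27
Reactants: 40 tertiary alcohol
Product: 43 target lactol CNP0167351.1, via triol acetal 41 (not isolated), via hydroxy aldehyde 42 (not isolated)
Conditions: Bu4NF, THF, 40 °C; then 1 M HCl (aq), THF, 23 °C
Reagents that add atoms: water, O
Why: Fluoride removes both silyl ethers, dilute acid hydrolyses the dioxane acetal, and the aldehyde is captured by the neighbouring secondary hydroxyl as the six-membered lactol (6-exo-trig hemiacetalisation); the trans fusion follows from the centres set in steps 19 and 22.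

**Compound list**

1 | 9-methoxy-9-borabicyclo[3.3.1]nonane | COB1C2CCCC1CCC2 | starting material
2 | isopropenylmagnesium bromide | CC(=C)[Mg]Br | starting material
3 | 9-(prop-1-en-2-yl)-9-borabicyclo[3.3.1]nonane | CC(=C)B1C2CCCC1CCC2 | intermediate
4 | cyclohex-2-en-1-one | O=C1C=CCCC1 | starting material
5 | 9-{[(3S)-3-(prop-1-en-2-yl)cyclohex-1-en-1-yl]oxy}-9-borabicyclo[3.3.1]nonane | CC(=C)[C@H]1CCCC(OB2C3CCCC2CCC3)=C1 | intermediate
6 | lithium (3S)-3-(prop-1-en-2-yl)cyclohex-1-en-1-olate | CC(=C)[C@H]1CCCC(O[Li])=C1 | intermediate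
7 | (2R,3S)-2-allyl-3-(prop-1-en-2-yl)cyclohexan-1-one | O=C1CCC[C@H](C(C)=C)[C@H]1CC=C | intermediate
8 | (3aR,7aS)-1-methyl-3,3a,5,6,7,7a-hexahydro-4H-inden-4-one (trans-fused) | O=C1CCC[C@H]2[C@H]1CC=C2C | intermediate
9 | (3aS,7aS)-1-methyl-3,3a,5,6,7,7a-hexahydro-4H-inden-4-one (cis-fused) | O=C1CCC[C@H]2[C@@H]1CC=C2C | intermediate
10 | (1S,3aS,7aS)-1-hydroxy-1-methyloctahydro-4H-inden-4-one (OH syn to 3a-H and 7a-H) | O=C1CCC[C@H]2[C@@H]1CC[C@]2(C)O | intermediate
11 | (1S,3aS,7aS)-1-methyl-1-[(triethylsilyl)oxy]octahydro-4H-inden-4-one | O=C1CCC[C@H]2[C@@H]1CC[C@]2(C)O[Si](CC)(CC)CC | intermediate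
12 | acetone | CC(C)=O | starting material
13 | benzeneselenol | [SeH]c1ccccc1 | starting material
14 | 2,2-bis(phenylselanyl)propane | CC(C)([Se]c1ccccc1)[Se]c1ccccc1 | intermediate
15 | [2-(phenylselanyl)propan-2-yl]lithium | [Li]C(C)(C)[Se]c1ccccc1 | intermediate
16 | cis-fused 1-methyl-4-[2-(phenylselanyl)propan-2-yl]-1-[(triethylsilyl)oxy]octahydro-1H-inden-4-ol (ring centres as in 11; carbinol epimer from convex-face attack) | O[C@]1(C(C)(C)[Se]c2ccccc2)CCC[C@H]3[C@@H]1CC[C@]3(C)O[Si](CC)(CC)CC | intermediate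
17 | cis-fused 1,4,4-trimethyl-1-[(triethylsilyl)oxy]octahydroazulen-5(1H)-one (3a-H, 8a-H and OSiEt3 syn) | O=C1CCC[C@H]2[C@H](CC[C@]2(C)O[Si](CC)(CC)CC)C1(C)C | intermediate
18 | cis-fused 1,4,4,6-tetramethyl-1-[(triethylsilyl)oxy]octahydroazulen-5(1H)-one (C-6 epimers) | O=C1C(C)CC[C@H]2[C@H](CC[C@]2(C)O[Si](CC)(CC)CC)C1(C)C | intermediate
19 | 5-trimethylsilyl enol ether of 18 | C[Si](C)(C)OC1=C(C)CC[C@H]2[C@H](CC[C@]2(C)O[Si](CC)(CC)CC)C1(C)C | intermediate
20 | cis-fused 1,4,4,6-tetramethyl-1-[(triethylsilyl)oxy]-2,3,3a,4,8,8a-hexahydroazulen-5(1H)-one | O=C1C(C)=CC[C@H]2[C@H](CC[C@]2(C)O[Si](CC)(CC)CC)C1(C)C | intermediate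
21 | cis-fused 1,4,4,6-tetramethyl-1-[(triethylsilyl)oxy]-1,2,3,3a,4,5,8,8a-octahydroazulen-5-ol (C-5 epimers) | OC1C(C)=CC[C@H]2[C@H](CC[C@]2(C)O[Si](CC)(CC)CC)C1(C)C | intermediate
22 | cis-fused 1,4,4,6-tetramethyl-1-[(triethylsilyl)oxy]-1,2,3,3a,4,7,8,8a-octahydroazulen-7-ol (C-7 epimers) | OC1C[C@H]2[C@H](CC[C@]2(C)O[Si](CC)(CC)CC)C(C)(C)C=C1C | intermediate
23 | cis-fused 1,4,4,6-tetramethyl-1-[(triethylsilyl)oxy]-2,3,3a,4,8,8a-hexahydroazulen-7(1H)-one | O=C1C[C@H]2[C@H](CC[C@]2(C)O[Si](CC)(CC)CC)C(C)(C)C=C1C | intermediate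
24 | (7R)-1,4,4,6-tetramethyl-1-[(triethylsilyl)oxy]-1,2,3,3a,4,7,8,8a-octahydroazulen-7-ol (OH anti to 3a-H and 8a-H) | O[C@@H]1C[C@H]2[C@H](CC[C@]2(C)O[Si](CC)(CC)CC)C(C)(C)C=C1C | intermediate
25 | ethyl 2-{1,4,4,6-tetramethyl-1-[(triethylsilyl)oxy]-1,2,3,3a,4,5,8,8a-octahydroazulen-5-yl}acetate (5-H syn to 3a-H and 8a-H) | CC1=CC[C@H]2[C@H](CC[C@]2(C)O[Si](CC)(CC)CC)C(C)(C)[C@@H]1CC(=O)OCC | intermediate
26 | 2-{1,4,4,6-tetramethyl-1-[(triethylsilyl)oxy]-1,2,3,3a,4,5,8,8a-octahydroazulen-5-yl}acetaldehyde | CC1=CC[C@H]2[C@H](CC[C@]2(C)O[Si](CC)(CC)CC)C(C)(C)[C@@H]1CC=O | intermediate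
27 | 1,4-dioxaspiro[4.5]dec-6-en-8-one | O=C1CCC2(OCCO2)C=C1 | starting material
28 | 7-iodo-1,4-dioxaspiro[4.5]dec-6-en-8-one | O=C1CCC2(OCCO2)C=C1I | intermediate
29 | 7-methyl-1,4-dioxaspiro[4.5]dec-6-en-8-one | O=C1CCC2(OCCO2)C=C1C | intermediate
30 | (8S)-7-methyl-1,4-dioxaspiro[4.5]dec-6-en-8-ol | O[C@H]1CCC2(OCCO2)C=C1C | intermediate
31 | tert-butyl{[(8S)-7-methyl-1,4-dioxaspiro[4.5]dec-6-en-8-yl]oxy}dimethylsilane | CC(C)(C)[Si](C)(C)O[C@H]1CCC2(OCCO2)C=C1C | intermediate
32 | (4S)-4-[(tert-butyldimethylsilyl)oxy]-3-methylcyclohex-2-en-1-one | O=C1C=C(C)[C@@H](O[Si](C)(C)C(C)(C)C)CC1 | intermediate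
33 | [2-(1,3-dioxan-2-yl)ethyl]magnesium bromide | Br[Mg]CCC1OCCCO1 | starting material
34 | tert-butyl({(1S,2S)-2-[2-(1,3-dioxan-2-yl)ethyl]-2-methyl-4-[(trimethylsilyl)oxy]cyclohex-3-en-1-yl}oxy)dimethylsilane (chain trans to OSi) | C[Si](C)(C)OC1=C[C@](C)(CCC2OCCCO2)[C@@H](O[Si](C)(C)C(C)(C)C)CC1 | intermediate
35 | lithium enolate corresponding to 34 | [Li]OC1=C[C@](C)(CCC2OCCCO2)[C@@H](O[Si](C)(C)C(C)(C)C)CC1 | intermediate
36 | aldol adduct: 2-(1-hydroxy-2-azulenylethyl)cyclohexanone, carbinol and α-centre as mixtures | CC1=CC[C@H]2[C@H](CC[C@]2(C)O[Si](CC)(CC)CC)C(C)(C)[C@@H]1CC(O)C1[C@](C)(CCC3OCCCO3)[C@@H](O[Si](C)(C)C(C)(C)C)CCC1=O | intermediate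
37 | methanesulfonate of 36 | CC1=CC[C@H]2[C@H](CC[C@]2(C)O[Si](CC)(CC)CC)C(C)(C)[C@@H]1CC(OS(C)(=O)=O)C1[C@](C)(CCC3OCCCO3)[C@@H](O[Si](C)(C)C(C)(C)C)CCC1=O | intermediate
38 | α-alkylidene ketone (E/Z) | CC1=CC[C@H]2[C@H](CC[C@]2(C)O[Si](CC)(CC)CC)C(C)(C)[C@@H]1CC=C1[C@](C)(CCC3OCCCO3)[C@@H](O[Si](C)(C)C(C)(C)C)CCC1=O | intermediate
39 | saturated ketone, tether equatorial and cis to the angular methyl | CC1=CC[C@H]2[C@H](CC[C@]2(C)O[Si](CC)(CC)CC)C(C)(C)[C@@H]1CC[C@H]1[C@](C)(CCC3OCCCO3)[C@@H](O[Si](C)(C)C(C)(C)C)CCC1=O | intermediate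
40 | tertiary alcohol, OH cis to the tether and the angular methyl | CC1=CC[C@H]2[C@H](CC[C@]2(C)O[Si](CC)(CC)CC)C(C)(C)[C@@H]1CC[C@H]1[C@](C)(CCC3OCCCO3)[C@@H](O[Si](C)(C)C(C)(C)C)CC[C@@]1(C)O | intermediate
41 | desilylated triol dioxane acetal | CC1=CC[C@H]2[C@H](CC[C@]2(C)O)C(C)(C)[C@@H]1CC[C@H]1[C@](C)(CCC3OCCCO3)[C@@H](O)CC[C@@]1(C)O | intermediate
42 | open-chain hydroxy aldehyde | CC1=CC[C@H]2[C@H](CC[C@]2(C)O)C(C)(C)[C@@H]1CC[C@H]1[C@](C)(CCC=O)[C@@H](O)CC[C@@]1(C)O | intermediate
43 | CNP0167351.1 (trans-fused lactol, equatorial anomeric OH) | CC1=CC[C@H]2[C@H](CC[C@]2(C)O)C(C)(C)[C@@H]1CC[C@H]1[C@]2(C)CC[C@@H](O)O[C@H]2CC[C@@]1(C)O | target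

**Totals**

Total step count: 27. Longest linear sequence: 20 steps (steps 1–5, 7–16, 23–27).

**Steps most likely to fail**

Step 8. The selenium may leave without the ring bond shifting (closure of an oxirane by the hydroxyl, or loss of a proton to an alkene), or the CH2 carbon may migrate in part. The fallback sets out from 11 and comes back at 17, and it generates the cation by alkene activation instead of by departure of a leaving group. Addition of isopropenylmagnesium bromide 2 (CeCl3, THF, −78 °C) to 11 gives the tertiary allylic alcohol 1-methyl-4-(prop-1-en-2-yl)-1-[(triethylsilyl)oxy]octahydro-1H-inden-4-ol F1. N-Bromosuccinimide in CH2Cl2/2-propanol at −20 °C forms the bromonium ion and triggers a halonium semipinacol ring enlargement to the 4-(bromomethyl)-1,4-dimethyl-1-[(triethylsilyl)oxy]octahydroazulen-5(1H)-one F2. Bu3SnH with azobisisobutyronitrile in toluene at 80 °C, run at high stannane concentration so that hydrogen transfer outruns a 1,2-acyl shift of the β-keto radical, then removes bromine and gives 17.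

Step 12. The perrhenate ester may ionise to an allyl cation that loses a proton (diene formation), or the equilibrium may stay on the side of 21. The fallback sets out from 20 and comes back at 22. Nucleophilic epoxidation (30 % H2O2, NaOH, MeOH, 0 °C) gives the 6,7-epoxy-1,4,4,6-tetramethyl-1-[(triethylsilyl)oxy]octahydroazulen-5(1H)-one F3, and Wharton transposition (N2H4·H2O, AcOH cat., MeOH) opens it to allylic alcohol 22.

Step 4. The tertiary radical may be trapped by O2 with poor facial selectivity, or be reduced to the alkane. The fallback sets out from 9 and comes back at 10. mCPBA (NaHCO3, CH2Cl2, 0 °C) epoxidises the cyclopentene from the convex face to the 1,2-epoxy-1-methyloctahydro-4H-inden-4-one F4. LiAlH4 (THF, 0 → 23 °C) opens the oxirane at its CH carbon and reduces the ketone to the 1-methyloctahydro-1H-indene-1,4-diol F5. Dess–Martin periodinane then oxidises only the secondary alcohol and returns 10.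

Further compounds
F1 | step 8 | cis-fused 1-methyl-4-(prop-1-en-2-yl)-1-[(triethylsilyl)oxy]octahydro-1H-inden-4-ol | O[C@]1(C(C)=C)CCC[C@H]2[C@@H]1CC[C@]2(C)O[Si](CC)(CC)CC
F2 | step 8 | cis-fused 4-(bromomethyl)-1,4-dimethyl-1-[(triethylsilyl)oxy]octahydroazulen-5(1H)-one (C-4 epimers) | O=C1CCC[C@H]2[C@H](CC[C@]2(C)O[Si](CC)(CC)CC)C1(C)CBr
F3 | step 12 | cis-fused 6,7-epoxy-1,4,4,6-tetramethyl-1-[(triethylsilyl)oxy]octahydroazulen-5(1H)-one | O=C1[C@@]2(C)O[C@H]2C[C@H]3[C@H](CC[C@]3(C)O[Si](CC)(CC)CC)C1(C)C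
F4 | step 4 | cis-fused 1,2-epoxy-1-methyloctahydro-4H-inden-4-one (oxirane on the convex face) | O=C1CCC[C@H]2[C@@H]1C[C@@H]1O[C@]21C
F5 | step 4 | cis-fused 1-methyloctahydro-1H-indene-1,4-diol (C-4 epimers) | OC1CCC[C@H]2[C@@H]1CC[C@]2(C)O
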